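**Retrosynthetic overview**
1. Target 13 ⇒ dibenzyl ether 12 ⇒ aldehyde 7 + aryl Grignard reagent 11. The aryl–carbinol bond is the last C–C bond, and 1,2-induction from ring carbon C3 (Felkin–Anh and chelate models agree) sets the carbinol centre.
2. 7 ⇒ 4 + acrolein 5 by cutting O1–C2 and C3–C4 of the oxolane. The only ring is closed in one operation: oxa-Michael addition (O1–C2), then enantioselective 5-exo-trig closure of an enamine-derived α-formyl radical onto the styrene (C3–C4).
3. Enabling feature: O1–C2–C3 plus the exocyclic carbinol carbon of 13 are a masked β-alkoxy aldehyde (acrolein) unit; O1–C5–C4 plus the benzylic CH2 and its guaiacyl ring are a masked (E)-coniferyl alcohol. C3 (aldehyde α-carbon) and C4 (styrene β-carbon) are both nucleophilic carbons and are joined by one-electron polarity reversal; the benzylic carbon ends as CH2 by hydrogen-atom transfer.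
4. 4 ⇐ 4-(benzyloxy)-3-methoxybenzaldehyde 1 (Horner–Wadsworth–Emmons olefination, then i-Bu2AlH); 11 ⇐ 4-bromo-2-methoxyphenol 8.

Key step: step 3

Remark: oxolane atoms are numbered O1, C2, C3 (bears the formyl or carbinol carbon), C4 (bears the arylmethyl group), C5 throughout; compounds 1, 2, 5, 8 and 9 are taken as commercial.

Step 1
Reactants: 1 4-(benzyloxy)-3-methoxybenzaldehyde; 2 triethyl phosphonoacetate
Product: 3 ethyl (2E)-3-[4-(benzyloxy)-3-methoxyphenyl]prop-2-enoate
Conditions: NaH, THF, 0 °C to rt
Reagents that add atoms: none
Why: Horner–Wadsworth–Emmons olefination of an aromatic aldehyde with a stabilised phosphonate anion should give the (E)-cinnamate, and the benzyl ether is inert to NaH.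

Step 2
Reactants: 3 ethyl (2E)-3-[4-(benzyloxy)-3-methoxyphenyl]prop-2-enoate
Product: 4 (2E)-3-[4-(benzyloxy)-3-methoxyphenyl]prop-2-en-1-ol
Conditions: i-Bu2AlH (2.5 equiv), CH2Cl2, −78 to 0 °C; aq. KNaC4H4O6 (potassium sodium tartrate) work-up
Reagents that add atoms: none
Why: 1,2-reduction of the conjugated ester by the aluminium hydride at low temperature should give the allylic alcohol without touching the styrene double bond or the benzyl ether.

Step 3
Reactants: 4 (2E)-3-[4-(benzyloxy)-3-methoxyphenyl]prop-2-en-1-ol; 5 acrolein (prop-2-enal)
Product: 7 (3R,4R)-4-{[4-(benzyloxy)-3-methoxyphenyl]methyl}oxolane-3-carbaldehyde, via ether aldehyde 6 (not isolated)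
Conditions: 5 (2 equiv), (2S,5R)-2-tert-butyl-3,5-dimethylimidazolidin-4-one·CF3CO2H (20 mol%), DME, 0 °C to rt, dark; excess 5 stripped in vacuo, fresh DME; then [Ir(Fmppy)2(dtbbpy)]PF6 (1 mol%; Fmppy = cyclometalated 2-(4-fluorophenyl)-4-methylpyridine, dtbbpy = 4,4'-di-tert-butyl-2,2'-bipyridine), 2,4,6-triisopropylbenzenethiol (20 mol%), trace H2O, blue LEDs, −20 °C
Reagents that add atoms: none
Why: Proposed new method: the imidazolidinone salt converts acrolein into an iminium ion that the allylic hydroxyl of 4 attacks at the unsubstituted β-carbon (oxa-Michael, bond O1–C2), and after removal of free acrolein the same amine turns ether aldehyde 6 into an E-enamine that the excited trivalent iridium photocatalyst oxidises to an electrophilic 3π-electron enaminyl radical; this radical closes the oxolane ring in 5-exo-trig mode on the styrene carbon next to the OCH2 group (bond C3–C4), the benzylic radical takes a hydrogen atom from the thiol, and divalent iridium reduces the thiyl radical to close all three cycles. The closest known reactions are the amine-catalysed conjugate addition of alcohols to enals and the photoredox/enamine/thiol triple-catalytic enantioselective α-alkylation of aldehydes with tethered olefins; what is new is running them as a relay in one flask with one amine, and only the compatibility of free acrolein with the thiol stands between them, which the evaporation of 5 addresses. C3 is set by the catalyst: its tert-butyl group fixes the enamine geometry and its 5-methyl group blocks one face, so that the (2S,5R) amine, the mirror image of the form that gives the opposite sense in related enamine radical alkylations, should deliver (3R). C4 is set by the chair-like 5-exo transition state, which puts the iminium-bearing carbon and the arylmethyl arm trans, giving (4R). The step needs exo regioselectivity and chemoselective oxidation of the enamine in the presence of the electron-rich styrene; the aryl group secures the first by stabilising the benzylic radical and matching the polarity of the electrophilic radical, and the lower oxidation potential of the enamine relative to the dialkoxystyrene secures the second.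

Step 4
Reactants: 8 4-bromo-2-methoxyphenol; 9 benzyl bromide
Product: 10 1-(benzyloxy)-4-bromo-2-methoxybenzene
Conditions: K2CO3, DMF, rt
Reagents that add atoms: none
Why: Williamson etherification of the phenoxide with benzyl bromide masks the acidic phenol before the organomagnesium reagent is made.

Step 5
Reactants: 7 (3R,4R)-4-{[4-(benzyloxy)-3-methoxyphenyl]methyl}oxolane-3-carbaldehyde; 10 1-(benzyloxy)-4-bromo-2-methoxybenzene
Product: 12 (R)-[4-(benzyloxy)-3-methoxyphenyl][(3R,4R)-4-{[4-(benzyloxy)-3-methoxyphenyl]methyl}oxolan-3-yl]methanol, via arylmagnesium bromide 11 (not isolated)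
Conditions: 10 (1.5 equiv), Mg, THF, 40 °C; then 7, CH2Cl2/THF, −78 °C; aq. NH4Cl
Reagents that add atoms: none
Why: Grignard addition to the α-branched aldehyde at −78 °C should outrun enolisation, and the new carbinol centre should be (R) by 1,2-induction from C3, because Felkin–Anh attack anti to ring carbon C4 (the larger branch) and attack on a magnesium chelate between the aldehyde oxygen and ring oxygen O1 both expose the same face.

Step 6
Reactants: 12 (R)-[4-(benzyloxy)-3-methoxyphenyl][(3R,4R)-4-{[4-(benzyloxy)-3-methoxyphenyl]methyl}oxolan-3-yl]methanol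
Product: 13 4-[(R)-hydroxy{(3R,4R)-4-[(4-hydroxy-3-methoxyphenyl)methyl]oxolan-3-yl}methyl]-2-methoxyphenol
Conditions: H2 (1 atm), 10% Pd/C, EtOAc/EtOH, rt, short reaction time
Reagents that add atoms: none
Why: hydrogenolysis of the two aryl benzyl ethers over Pd/C under neutral conditions should be much faster than cleavage of the secondary benzylic C–OH bond, so both phenols are released and the three stereocentres are untouched.

**Compound list**
1 | 4-(benzyloxy)-3-methoxybenzaldehyde | COc1cc(C=O)ccc1OCc1ccccc1 | starting material
2 | triethyl phosphonoacetate | CCOC(=O)CP(=O)(OCC)OCC | starting material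
3 | ethyl (2E)-3-[4-(benzyloxy)-3-methoxyphenyl]prop-2-enoate | CCOC(=O)/C=C/c1ccc(OCc2ccccc2)c(OC)c1 | intermediate
4 | (2E)-3-[4-(benzyloxy)-3-methoxyphenyl]prop-2-en-1-ol | OC/C=C/c1ccc(OCc2ccccc2)c(OC)c1 | intermediate
5 | acrolein (prop-2-enal) | C=CC=O | starting material
6 | 3-{[(2E)-3-[4-(benzyloxy)-3-methoxyphenyl]prop-2-en-1-yl]oxy}propanal | O=CCCOC/C=C/c1ccc(OCc2ccccc2)c(OC)c1 | intermediate
7 | (3R,4R)-4-{[4-(benzyloxy)-3-methoxyphenyl]methyl}oxolane-3-carbaldehyde | COc1cc(C[C@H]2COC[C@@H]2C=O)ccc1OCc1ccccc1 | intermediate
8 | 4-bromo-2-methoxyphenol | COc1cc(Br)ccc1O | starting material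
9 | benzyl bromide | BrCc1ccccc1 | starting material
10 | 1-(benzyloxy)-4-bromo-2-methoxybenzene | COc1cc(Br)ccc1OCc1ccccc1 | intermediate
11 | [4-(benzyloxy)-3-methoxyphenyl]magnesium bromide | COc1cc([Mg]Br)ccc1OCc1ccccc1 | intermediate
12 | (R)-[4-(benzyloxy)-3-methoxyphenyl][(3R,4R)-4-{[4-(benzyloxy)-3-methoxyphenyl]methyl}oxolan-3-yl]methanol | COc1cc(C[C@H]2COC[C@@H]2[C@@H](O)c2ccc(OCc3ccccc3)c(OC)c2)ccc1OCc1ccccc1 | intermediate
13 | 4-[(R)-hydroxy{(3R,4R)-4-[(4-hydroxy-3-methoxyphenyl)methyl]oxolan-3-yl}methyl]-2-methoxyphenol | COc1cc(C[C@H]2COC[C@@H]2[C@@H](O)c2ccc(O)c(OC)c2)ccc1O | target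

**Totals**
Total step count: 6. Longest linear sequence: 5 steps (steps 1, 2, 3, 5, 6); step 4 is a one-step side branch.

**Steps most likely to fail**

Step 3 (proposed new method). The oxa-Michael equilibrium may not be driven far enough by the amine salt, or acrolein may oligomerise. During irradiation, retro-oxa-Michael release of acrolein may consume the thiol co-catalyst by thia-Michael addition and stall hydrogen-atom transfer. Enantiofacial control may also be eroded if the cis isomer epimerises at C3. The fallback sets out from 4 and comes back at 7, with the two bond formations uncoupled and each done by known chemistry. Trimethylphosphine-catalysed hydroalkoxylation of acrolein with 4 (PMe3 5 mol%, THF, rt) gives 6, which is now isolated and purified. Pure 6 is then submitted to the established triple-catalytic intramolecular aldehyde α-alkylation (same iridium photocatalyst, imidazolidinone salt and thiol, DME, blue LEDs), with no acrolein in the flask, to give 7. This fallback makes no compound outside the list (F0).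

Step 5. Facial selectivity at the aldehyde may be poor because the two ring branches on the α-carbon differ little in size, and the basic Grignard reagent may enolise the aldehyde and epimerise C3. The fallback sets out from the crude product of step 5 (12 together with its carbinol epimer) and comes back at 12, replacing substrate control by reagent control. Oxidation of the mixture with Dess–Martin periodinane (CH2Cl2, NaHCO3, rt) gives the single ketone [4-(benzyloxy)-3-methoxyphenyl][(3R,4R)-4-{[4-(benzyloxy)-3-methoxyphenyl]methyl}oxolan-3-yl]methanone F1, whose α-centre is held trans thermodynamically. Corey–Bakshi–Shibata reduction with (S)-2-methyl-CBS-oxazaborolidine and BH3·SMe2 (THF, −40 °C), with the aryl group as the large substituent, should then give the (R)-carbinol 12. Note that simple hydride reduction of F1 is expected to favour the wrong epimer, so the catalyst has to override the substrate.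

Step 6. Once the para phenol is free, the electron-rich benzylic C–OH bond may be over-reduced, giving the deoxygenated dibenzyl oxolane. The fallback sets out from 7 and 8 and comes back at 13, moving hydrogenolysis ahead of the carbinol and ending with fluoride. Hydrogenolysis of 7 (H2, 10% Pd/C, EtOAc) gives (3R,4R)-4-[(4-hydroxy-3-methoxyphenyl)methyl]oxolane-3-carbaldehyde F2. Silylation (TBSCl, imidazole, DMF) gives (3R,4R)-4-({4-[(tert-butyldimethylsilyl)oxy]-3-methoxyphenyl}methyl)oxolane-3-carbaldehyde F3. In parallel 8 is silylated in the same way to (4-bromo-2-methoxyphenoxy)(tert-butyl)dimethylsilane F4, which with Mg in THF gives {4-[(tert-butyldimethylsilyl)oxy]-3-methoxyphenyl}magnesium bromide F5. Addition of F5 to F3 at −78 °C, under the same stereocontrol as in step 5, gives (R)-{4-[(tert-butyldimethylsilyl)oxy]-3-methoxyphenyl}[(3R,4R)-4-({4-[(tert-butyldimethylsilyl)oxy]-3-methoxyphenyl}methyl)oxolan-3-yl]methanol F6. Bu4NF buffered with AcOH (THF, 0 °C) then releases 13.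

**Further compounds**
F0 | step 3 | none | none
F1 | step 5 | [4-(benzyloxy)-3-methoxyphenyl][(3R,4R)-4-{[4-(benzyloxy)-3-methoxyphenyl]methyl}oxolan-3-yl]methanone | COc1cc(C[C@H]2COC[C@@H]2C(=O)c2ccc(OCc3ccccc3)c(OC)c2)ccc1OCc1ccccc1
F2 | step 6 | (3R,4R)-4-[(4-hydroxy-3-methoxyphenyl)methyl]oxolane-3-carbaldehyde | COc1cc(C[C@H]2COC[C@@H]2C=O)ccc1O
F3 | step 6 | (3R,4R)-4-({4-[(tert-butyldimethylsilyl)oxy]-3-methoxyphenyl}methyl)oxolane-3-carbaldehyde | COc1cc(C[C@H]2COC[C@@H]2C=O)ccc1O[Si](C)(C)C(C)(C)C
F4 | step 6 | (4-bromo-2-methoxyphenoxy)(tert-butyl)dimethylsilane | COc1cc(Br)ccc1O[Si](C)(C)C(C)(C)C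
F5 | step 6 | {4-[(tert-butyldimethylsilyl)oxy]-3-methoxyphenyl}magnesium bromide | COc1cc([Mg]Br)ccc1O[Si](C)(C)C(C)(C)C
F6 | step 6 | (R)-{4-[(tert-butyldimethylsilyl)oxy]-3-methoxyphenyl}[(3R,4R)-4-({4-[(tert-butyldimethylsilyl)oxy]-3-methoxyphenyl}methyl)oxolan-3-yl]methanol | COc1cc(C[C@H]2COC[C@@H]2[C@@H](O)c2ccc(O[Si](C)(C)C(C)(C)C)c(OC)c2)ccc1O[Si](C)(C)C(C)(C)C
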